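**Retrosynthetic overview**
- The aryl C-1–C(=O) bond and the whole resorcinol ring are made together: the terminal carbanion of the heptane-2,4,6-trione trianion opens a 6,7-cyclic carbonate of the core, and the resulting triketo ester aromatises by aldol closure.
- Enabling feature: the cis O-6/O-7 diol (secondary C-6, tertiary C-7) of the cyclohexene ring can be bridged as a five-membered 1,3-dioxolan-2-one whose carbonyl carbon is the future ester carbon; the 2,4-dihydroxy-6-methylphenyl ring is a folded C8 tetraketide (C7 triketone + that carbonyl carbon).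
- Core: gold-catalysed 6-endo-dig closure of the pyran ring on an ynenone, made from an enone by Baylis–Hillman hydroxymethylation (C-1) and conjugate alkynylation/selenoxide elimination (C-3, C-4, side chain).
- Enone from (R)-carvone: epoxidation sets C-6/C-7, CO2 insertion with retention gives the carbonate, Criegee dealkenylation/elimination removes the isopropenyl group.
- Ring order: cyclohexane (chiral pool) → dioxolanone (temporary) → pyran → benzene ring (key step, dioxolanone opened); C-8 is a silyl-protected carbinol during the anionic step and is re-oxidised afterwards.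

Key step: step 11

Assumption: (E)-pent-2-en-4-yn-1-ol (1) and heptane-2,4,6-trione (21) are taken as purchasable, and the isochromene numbering of the target (C-1 = OCH2, O-2, C-3, C-4, C-4a, C-5 = CH2, C-6 = CH–O, C-7 = C(CH3)OH, C-8 = C=O, C-8a) is used for every core intermediate.

**Route**

Step 1
Reactants: 1 (E)-pent-2-en-4-yn-1-ol
Product: 2 (E)-tert-butyl(pent-2-en-4-yn-1-yloxy)diphenylsilane
Conditions: TBDPSCl, imidazole, CH2Cl2, 0 °C → rt
Reagents that add atoms: tert-butyl(chloro)diphenylsilane, CC(C)(C)[Si](Cl)(c1ccccc1)c1ccccc1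
Why: Standard silylation of a primary alcohol gives a bulky silyl ether that should survive every later step up to the final fluoride treatment and leaves the (E)-alkene untouched.

Step 2
Reactants: 3 (R)-(−)-carvone
Product: 4 (1R,4R,6R)-1-methyl-4-(prop-1-en-2-yl)-7-oxabicyclo[4.1.0]heptan-2-one
Conditions: 30% H2O2, NaOH (cat.), MeOH, 0 °C
Reagents that add atoms: hydrogen peroxide, OO
Why: Weitz–Scheffer nucleophilic epoxidation, in which hydroperoxide adds to C-6 anti to the isopropenyl group on C-4a, so that the chiral-pool centre fixes both C-6 and C-7 (epoxide oxygen on the face that the two target oxygens occupy).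

Step 3
Reactants: 4 trans-carvone oxide
Product: 5 (3aR,5R,7aR)-7a-methyl-5-(prop-1-en-2-yl)hexahydro-1,3-benzodioxole-2,7-dione (cis-fused 6,7-carbonate)
Conditions: CO2 (15 bar), Al(III) amino-tris(phenolate) complex (1 mol%), PPNCl (3 mol%), 2-butanone, 85 °C
Reagents that add atoms: carbon dioxide, O=C=O
Why: Halide-cocatalysed cycloaddition of CO2 to an epoxide: chloride opens the oxirane with inversion, the alkoxide takes up CO2 and the carbonate oxygen displaces chloride with a second inversion, so the cis-fused 1,3-dioxolan-2-one should form with overall retention at C-6 and C-7, and its carbonyl carbon is the future ester carbon.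

Step 4
Reactants: 5 carvone-derived cyclic carbonate
Product: 8 (3aR,7aR)-7a-methyl-3a,4-dihydro-1,3-benzodioxole-2,7(7aH)-dione, via methoxy hydroperoxide 6 (not isolated), via β-acetoxy ketone 7 (not isolated)
Conditions: O3, CH2Cl2/MeOH, −78 °C; Ac2O, Et3N, DMAP (cat.), −78 °C → rt; then DBU (1.05 equiv), CH2Cl2, 0 °C
Reagents that add atoms: none
Why: Ozonolysis in methanol followed by Criegee rearrangement of the peracetate turns the isopropenyl group into an acetoxy group at C-4a, and E1cB loss of acetic acid from this β-acetoxy ketone can only give the conjugated C-8a=C-4a enone, the C-6/C-7 centres being untouched.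

Step 5
Reactants: 8 enone carbonate
Product: 9 (3aR,7aR)-6-(hydroxymethyl)-7a-methyl-3a,4-dihydro-1,3-benzodioxole-2,7(7aH)-dione
Conditions: 37% aq. HCHO, DMAP (0.2 equiv), THF, rt
Reagents that add atoms: formaldehyde, C=O
Why: Morita–Baylis–Hillman reaction: DMAP adds reversibly to C-4a, the enolate is hydroxymethylated at C-8a by formaldehyde and the catalyst is expelled again, which installs C-1 without creating a stereocenter.

Step 6
Reactants: 9 hydroxymethyl enone; 2 silyl-protected enyne
Product: 14 α-phenylseleno ketone (SePh on C-8a trans to the alkynyl group on C-4a; C-1 oxygen as TMS ether), via TMS ether 10 (not isolated), via lithium acetylide 11 (not isolated), via alkynylzinc bromide 12 (not isolated), via silyl enol ether 13 (not isolated)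
Conditions: 9, TMSOTf, 2,6-lutidine, Et2O, −78 °C; add alkynylzinc bromide (from 2, n-BuLi, THF, −78 °C; ZnBr2) and TMSOTf, −78 → −30 °C; PhSeCl, −78 °C; pH 7 work-up
Reagents that add atoms: trimethylsilyl triflate, C[Si](C)(C)OS(=O)(=O)C(F)(F)F; benzeneselenenyl chloride, Cl[Se]c1ccccc1
Why: Silyl-triflate-promoted conjugate addition of an alkynylzinc halide gives the tetrasubstituted silyl enol ether regiospecifically, and selenenylation of that enol ether should occur anti to the pseudoaxial alkynyl group, placing selenium syn to H-4a; both new centres are temporary.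

Step 7
Reactants: 14 α-phenylseleno ketone
Product: 17 (3aR,7aR)-6-(hydroxymethyl)-7a-methyl-5-[(E)-5-(tert-butyldiphenylsilyloxy)pent-3-en-1-yn-1-yl]-3a,4-dihydro-1,3-benzodioxole-2,7(7aH)-dione, via selenoxide 15 (not isolated), via TMS-protected ynenone 16 (not isolated)
Conditions: 30% H2O2, pyridine, CH2Cl2, 0 °C → rt; then 10% aq. citric acid, THF
Reagents that add atoms: none
Why: Selenoxide syn-elimination uses the syn hydrogen on C-4a and not a hydrogen of the CH2O group (selenoxides eliminate away from oxygen), which restores the C-8a=C-4a enone, and the mild acid wash cleaves the primary trimethylsilyl ether.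

Step 8
Reactants: 17 hydroxy ynenone
Product: 18 (6R,7R)-6,7-(carbonyldioxy)-7-methyl-3-[(E)-3-(tert-butyldiphenylsilyloxy)prop-1-en-1-yl]-6,7-dihydro-1H-isochromen-8(5H)-one
Conditions: Ph3PAuCl (2 mol%), AgOTf (2 mol%), CH2Cl2, rt
Reagents that add atoms: none
Why: Gold(I)-catalysed 6-endo-dig hydroalkoxylation: the alkyne terminus C-3 is the δ-carbon of the ynenone and carries the vinyl group, so the primary alcohol on C-1 should attack there and close the 1H-isochromene ring rather than a five-membered ring.

Step 9
Reactants: 18 bicyclic ketone carbonate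
Product: 19 8-hydroxy compound (C-8 epimers; 6,7-carbonate and configuration as in 18)
Conditions: NaBH4, CeCl3·7H2O, MeOH/CH2Cl2, −40 °C
Reagents that add atoms: none
Why: Luche reduction delivers hydride 1,2 to the hindered doubly vinylogous ester ketone at low temperature without opening the carbonate, and the new C-8 centre is temporary, so either epimer serves.

Step 10
Reactants: 19 allylic alcohol
Product: 20 8-O-triethylsilyl ether of 19
Conditions: TESCl, imidazole, DMAP (cat.), CH2Cl2, 0 °C
Reagents that add atoms: chlorotriethylsilane, CC[Si](Cl)(CC)CC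
Why: Silylation of the secondary allylic alcohol prevents its alkoxide from attacking the neighbouring carbonate (carbonate migration) under the basic conditions of step 11.

Step 11
Reactants: 20 silyl-protected cyclic carbonate; 21 heptane-2,4,6-trione
Product: 24 6-O-(2,4-dihydroxy-6-methylbenzoyl) ester with free 7-OH (8-O-TES; side chain O-TBDPS), via trilithium trianion 22 (not isolated), via open-chain trioxooctanoate 23 (not isolated)
Conditions: 21 (3 equiv), LDA (8.8 equiv), THF, 0 °C; add 20, −40 → 0 °C; AcOH quench, then aq. NaHCO3/Na2CO3 (pH 9)–THF, 25 °C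
Reagents that add atoms: none
Why: Proposed new method: the terminal carbanion of trianion 22 adds to the carbonate carbonyl of 20, the tetrahedral intermediate opens by loss of the more hindered tertiary O-7 alkoxide to give the secondary 3,5,7-trioxooctanoate 23 (held as its unreactive enolate), and at pH 9 its most acidic C-2 methylene attacks the terminal methyl ketone, after which the adduct dehydrates and enolises to the 2,4-dihydroxy-6-methylbenzoate. The closest known reactions are the acylation or carboxylation of β-polyketone polyanions with esters or CO2 followed by biomimetic aldol aromatisation to resorcylates, and the opening of secondary/tertiary 1,2-diol carbonates by aryllithiums to the secondary aroate. One ring is closed, the benzene ring, by a 6-(enolendo)-exo-trig aldol addition followed by aromatising dehydration, while the dioxolanone ring is opened. No stereocenter is formed, and C-6 and C-7 are untouched because only acyl C–O bonds are made and broken. The step needs C-acylation at the terminal carbon (the only non-stabilised carbanion of 22), retention of the acyl group on O-6 (cleavage toward the tertiary, more crowded O-7), and aldol rather than Claisen or lactone cyclisation (the hindered secondary alkoxy group is a poor leaving group); base-induced loss of the C-6 oxygen is excluded because C-8 is at the alcohol level and no enolate can reach C-5.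

Step 12
Reactants: 24 orsellinate ester
Product: 25 8-hydroxy orsellinate (C-8 epimers; side chain O-TBDPS)
Conditions: Et3N·3HF, THF, 0 °C → rt
Reagents that add atoms: none
Why: Fluoride cleaves the secondary triethylsilyl ether much faster than the primary tert-butyldiphenylsilyl ether, and the nearly neutral reagent avoids ionisation of the acid-sensitive dienyl carbinol.

Step 13
Reactants: 25 allylic alcohol
Product: 26 O-TBDPS-entonaemin A
Conditions: activated MnO2, CH2Cl2, rt
Reagents that add atoms: none
Why: Manganese dioxide oxidises only the allylic C-8 carbinol, which is activated by the dienol ether, to the vinylogous ester ketone, while the tertiary alcohol, the phenols and the silylated primary alcohol are left alone.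

Step 14
Reactants: 26 O-TBDPS-entonaemin A
Product: 27 entonaemin A
Conditions: HF·pyridine, pyridine, THF, 0 °C → rt
Reagents that add atoms: none
Why: Buffered fluoride desilylation frees the primary allylic alcohol under non-basic conditions, so that base-induced elimination of the C-6 ester through the dienolate cannot occur.

**Compound list**

1 | (E)-pent-2-en-4-yn-1-ol | C#C/C=C/CO | starting material
2 | (E)-tert-butyl(pent-2-en-4-yn-1-yloxy)diphenylsilane | C#C/C=C/CO[Si](c1ccccc1)(c1ccccc1)C(C)(C)C | intermediate
3 | (R)-(−)-carvone, (5R)-2-methyl-5-(prop-1-en-2-yl)cyclohex-2-en-1-one | CC1=CC[C@H](CC1=O)C(C)=C | starting material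
4 | (1R,4R,6R)-1-methyl-4-(prop-1-en-2-yl)-7-oxabicyclo[4.1.0]heptan-2-one (epoxide trans to isopropenyl) | O1[C@@H]2C[C@@H](C(C)=C)CC(=O)[C@]12C | intermediate
5 | (3aR,5R,7aR)-7a-methyl-5-(prop-1-en-2-yl)hexahydro-1,3-benzodioxole-2,7-dione (cis-fused carbonate, trans to isopropenyl) | O=C1O[C@@H]2C[C@@H](C(C)=C)CC(=O)[C@]2(C)O1 | intermediate
6 | α-methoxy hydroperoxide of 5 (2-hydroperoxy-2-methoxypropan-2-yl group on C-4a, epimers at that carbon) | O=C1O[C@@H]2C[C@@H](C(C)(OC)OO)CC(=O)[C@]2(C)O1 | intermediate (not isolated)
7 | β-acetoxy ketone (acetoxy on C-4a with retention; carbonate as in 5) | O=C1O[C@@H]2C[C@@H](OC(C)=O)CC(=O)[C@]2(C)O1 | intermediate (not isolated)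
8 | (3aR,7aR)-7a-methyl-3a,4-dihydro-1,3-benzodioxole-2,7(7aH)-dione | O=C1O[C@@H]2CC=CC(=O)[C@]2(C)O1 | intermediate
9 | (3aR,7aR)-6-(hydroxymethyl)-7a-methyl-3a,4-dihydro-1,3-benzodioxole-2,7(7aH)-dione | O=C1O[C@@H]2CC=C(CO)C(=O)[C@]2(C)O1 | intermediate
10 | O-trimethylsilyl ether of 9 | O=C1O[C@@H]2CC=C(CO[Si](C)(C)C)C(=O)[C@]2(C)O1 | intermediate (not isolated)
11 | lithium acetylide of 2 | [Li]C#C/C=C/CO[Si](c1ccccc1)(c1ccccc1)C(C)(C)C | intermediate (not isolated)
12 | alkynylzinc bromide of 2 | Br[Zn]C#C/C=C/CO[Si](c1ccccc1)(c1ccccc1)C(C)(C)C | intermediate (not isolated)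
13 | trimethylsilyl enol ether (C-8 OTMS, C-8a=C-8; alkynyl on C-4a, epimers; C-1 OTMS) | O=C1O[C@@H]2CC(C#C/C=C/CO[Si](c3ccccc3)(c3ccccc3)C(C)(C)C)C(CO[Si](C)(C)C)=C(O[Si](C)(C)C)[C@]2(C)O1 | intermediate (not isolated)
14 | α-phenylseleno ketone (SePh on C-8a trans to alkynyl on C-4a; these two temporary centres not controlled relative to the carbonate; C-1 OTMS) | O=C1O[C@@H]2CC(C#C/C=C/CO[Si](c3ccccc3)(c3ccccc3)C(C)(C)C)C(CO[Si](C)(C)C)([Se]c3ccccc3)C(=O)[C@]2(C)O1 | intermediate
15 | selenoxide of 14 | O=C1O[C@@H]2CC(C#C/C=C/CO[Si](c3ccccc3)(c3ccccc3)C(C)(C)C)C(CO[Si](C)(C)C)([Se](=O)c3ccccc3)C(=O)[C@]2(C)O1 | intermediate (not isolated)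
16 | O-trimethylsilyl ether of 17 | O=C1O[C@@H]2CC(C#C/C=C/CO[Si](c3ccccc3)(c3ccccc3)C(C)(C)C)=C(CO[Si](C)(C)C)C(=O)[C@]2(C)O1 | intermediate (not isolated)
17 | (3aR,7aR)-6-(hydroxymethyl)-7a-methyl-5-[(E)-5-(tert-butyldiphenylsilyloxy)pent-3-en-1-yn-1-yl]-3a,4-dihydro-1,3-benzodioxole-2,7(7aH)-dione | O=C1O[C@@H]2CC(C#C/C=C/CO[Si](c3ccccc3)(c3ccccc3)C(C)(C)C)=C(CO)C(=O)[C@]2(C)O1 | intermediate
18 | (6R,7R)-6,7-(carbonyldioxy)-7-methyl-3-[(E)-3-(tert-butyldiphenylsilyloxy)prop-1-en-1-yl]-6,7-dihydro-1H-isochromen-8(5H)-one | O=C1O[C@@H]2CC3=C(COC(/C=C/CO[Si](c4ccccc4)(c4ccccc4)C(C)(C)C)=C3)C(=O)[C@]2(C)O1 | intermediate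
19 | 8-hydroxy analogue of 18 (5,6,7,8-tetrahydro-1H-isochromen-8-ol; 6,7-carbonate and configuration as in 18; C-8 epimers) | O=C1O[C@@H]2CC3=C(COC(/C=C/CO[Si](c4ccccc4)(c4ccccc4)C(C)(C)C)=C3)C(O)[C@]2(C)O1 | intermediate
20 | 8-O-triethylsilyl ether of 19 | O=C1O[C@@H]2CC3=C(COC(/C=C/CO[Si](c4ccccc4)(c4ccccc4)C(C)(C)C)=C3)C(O[Si](CC)(CC)CC)[C@]2(C)O1 | intermediate
21 | heptane-2,4,6-trione | CC(=O)CC(=O)CC(C)=O | starting material
22 | trilithium trianion of heptane-2,4,6-trione | [Li+].[Li+].[Li+].C=C([O-])C=C([O-])C=C(C)[O-] | intermediate (not isolated)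
23 | 3,5,7-trioxooctanoate of the C-6 oxygen (7-OH free; 8-O-TES; side chain O-TBDPS; 6,7-configuration as in 18) | CC(=O)CC(=O)CC(=O)CC(=O)O[C@@H]1CC2=C(COC(/C=C/CO[Si](c3ccccc3)(c3ccccc3)C(C)(C)C)=C2)C(O[Si](CC)(CC)CC)[C@]1(C)O | intermediate (not isolated)
24 | 7-hydroxy-7-methyl-8-(triethylsilyloxy)-3-[(E)-3-(tert-butyldiphenylsilyloxy)prop-1-en-1-yl]-5,6,7,8-tetrahydro-1H-isochromen-6-yl 2,4-dihydroxy-6-methylbenzoate (6,7-cis as in target; C-8 epimers) | Cc1cc(O)cc(O)c1C(=O)O[C@@H]1CC2=C(COC(/C=C/CO[Si](c3ccccc3)(c3ccccc3)C(C)(C)C)=C2)C(O[Si](CC)(CC)CC)[C@]1(C)O | intermediate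
25 | 8-hydroxy analogue of 24 (TES removed; C-8 epimers) | Cc1cc(O)cc(O)c1C(=O)O[C@@H]1CC2=C(COC(/C=C/CO[Si](c3ccccc3)(c3ccccc3)C(C)(C)C)=C2)C(O)[C@]1(C)O | intermediate
26 | O-TBDPS-entonaemin A, (6R,7R)-7-hydroxy-7-methyl-8-oxo-3-[(E)-3-(tert-butyldiphenylsilyloxy)prop-1-en-1-yl]-5,6,7,8-tetrahydro-1H-isochromen-6-yl 2,4-dihydroxy-6-methylbenzoate | Cc1cc(O)cc(O)c1C(=O)O[C@@H]1CC2=C(COC(/C=C/CO[Si](c3ccccc3)(c3ccccc3)C(C)(C)C)=C2)C(=O)[C@]1(C)O | intermediate
27 | entonaemin A, (6R,7R)-7-hydroxy-3-[(E)-3-hydroxyprop-1-en-1-yl]-7-methyl-8-oxo-5,6,7,8-tetrahydro-1H-isochromen-6-yl 2,4-dihydroxy-6-methylbenzoate | Cc1cc(O)cc(O)c1C(=O)O[C@@H]1CC2=C(COC(/C=C/CO)=C2)C(=O)[C@]1(C)O | target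

**Step count and risks**

Total step count: 14. Longest linear sequence: 13 steps (3 → 27, steps 2–14); step 1 is a one-step side branch.

Steps most likely to fail:

1. Step 11 (the step that carries the label "Proposed new method:"). The trianion may transfer a proton instead of acylating. The tetrahedral intermediate may collapse toward the secondary O-6 alkoxide, leaving the acyl group on O-7. The triketo ester may also cyclise by the Claisen or lactone pathway and expel the core alcohol. Fallback with known chemistry, setting out from 20: orcinol should be allylated (allyl bromide, K2CO3, acetone) to 1,3-bis(allyloxy)-5-methylbenzene F1. Bromination with NBS (MeCN, 0 °C) para to one allyloxy group should give 1,5-bis(allyloxy)-2-bromo-3-methylbenzene F2. Bromine–lithium exchange (n-BuLi, THF, −78 °C) and addition of the aryllithium to carbonate 20 at −78 °C (aryllithium opening of a secondary/tertiary cyclic carbonate, where acyl migration can still correct the regiochemistry) should give the bis-O-allyl ester F3. Pd(PPh3)4/morpholine (THF, rt) should remove both allyl groups, and the route is rejoined at 24.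

2. Step 3. The hindered trisubstituted epoxy ketone may not turn over, or the Lewis acid may trigger an acyl shift of the epoxy ketone instead of CO2 uptake. Fallback, setting out from 4: opening with MgBr2·OEt2 (Et2O, 0 °C) should give the trans-bromohydrin F4 (bromine on C-6 anti to the C-7 hydroxyl). Cs2CO3 under CO2 (1 atm, DMF, rt) should then carboxylate the tertiary alkoxide and close the carbonate by intramolecular SN2 displacement of bromide. This is the same double inversion done stepwise, and it returns at 5.

3. Step 4. During the base treatment the enone may lose the C-6 carbonate oxygen by vinylogous E1cB elimination through the dienolate, or the Criegee rearrangement may stall. Fallback, setting out from 5 and returning at 8: ozonolysis in methanol to hydroperoxide 6, followed directly by FeSO4·7H2O/Cu(OAc)2 (MeOH, −20 °C → rt). Fe(II) cleaves the peroxide, the alkoxy radical expels methyl acetate by β-scission, and Cu(II) oxidises the C-4a radical to the conjugated alkene under neutral conditions. No new compound is made.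

Further compounds
F1 | step 11 | 1,3-bis(allyloxy)-5-methylbenzene | Cc1cc(OCC=C)cc(OCC=C)c1
F2 | step 11 | 1,5-bis(allyloxy)-2-bromo-3-methylbenzene | Cc1cc(OCC=C)cc(OCC=C)c1Br
F3 | step 11 | 2,4-bis(allyloxy)-6-methylbenzoate of the C-6 oxygen (7-OH free; 8-O-TES; side chain O-TBDPS; C-8 epimers) | Cc1cc(OCC=C)cc(OCC=C)c1C(=O)O[C@@H]1CC2=C(COC(/C=C/CO[Si](c3ccccc3)(c3ccccc3)C(C)(C)C)=C2)C(O[Si](CC)(CC)CC)[C@]1(C)O
F4 | step 3 | trans-bromohydrin of 4 (3-bromo-2-hydroxy-2-methyl-5-(prop-1-en-2-yl)cyclohexan-1-one, Br anti to OH) | Br[C@H]1C[C@@H](C(C)=C)CC(=O)[C@]1(C)O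
F0 | step 4 | none | none
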